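A closed, stirred vessel held at constant temperature is thought to carry starting material through intermediate A, intermediate B and intermediate C to target, which reacts on to the over-reaction products, while protic impurity diverts some starting material to quenched substrate.

in all of them: protic impurity 0.0365 M

|  | starting material | temperature | remark | time |
|---|---|---|---|---|
| delta | 0.036 M | 15 °C | run made earlier |  |
| beta | 0.055 M | 42 °C | run made earlier |  |
| west | 0.073 M | 65 °C |  | 4.0 min |
| east | 0.073 M | 50 °C |  | 4.0 min |
| south-east | 0.073 M | 35 °C |  | 4.0 min |
| north-west | 0.073 M | 20 °C |  | 4.0 min |

- delta (time / min: target / %): 4.00: 0; 12.0: 1.9; 20.0: 3.1; 30.0: 5.8; 50.0: 19.3; 60.0: 26.0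
- beta (time / min: target / %): 1.33: 10.0; 2.00: 18.4; 3.00: 32.6; 6.00: 40.8; 10.0: 21.6; 15.0: 7.1

(readings scatter by 1 percentage point)

- what may be going on: starting material -> intermediate A; intermediate A -> intermediate B; intermediate B -> intermediate C; intermediate C -> target; target -> over-reaction product A; target -> over-reaction product B; starting material + protic impurity -> quenched substrate

- the flask with the highest amount of target, in percent of the starting material charged ("all alike" if they lie within 1.5 percentage points) (west / east / south-east / north-west / all alike)
- final target, as a percentage of the starting material charged, in west
- final target, as a percentage of the starting material charged, in east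
- final target, as a percentage of the starting material charged, in south-east
- final target, as a percentage of the starting material charged, in north-west

1. Taken as first order, the chain steps give a curve in percent of charge that does not depend on the charge. The quench is a second-order correction, and this reckoning leaves it out. The delta and beta runs can therefore be compared despite their different charges.

2. A rate constant grows with temperature according to its activation energy. If the steps share one activation energy, heating speeds the clock and leaves the shape of the curve unchanged. That shared value is an assumption.

3. The delta run reads 19.3% at 50.0 min and the beta run reads 18.4% at 2.00 min, which agree within about the scatter of 1 percentage point. The clock ratio between 15 °C and 42 °C therefore reads 25.0, which gives a shared activation energy, as a reading, of 90.0 kJ/mol.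

4. At this activation energy, the 4.0 min in east count as 9.36 min of the beta run. This is east's beta-equivalent time: the minutes at the beta temperature that give the same progress as a flask's own minutes. It lies between the beta readings at 6.00 min and 10.0 min, and straight interpolation gives 24.7%.

5. South-east has a beta-equivalent time of 1.83 min, which interpolates to 16.3%. This reckoning therefore puts east higher than south-east.

6. West has a beta-equivalent time of 41.4 min, later than the last beta reading, so west should hold less than that reading's 7.1%.

7. North-west has a beta-equivalent time of 0.304 min. On the delta clock this is 7.60 min, between the delta readings at 4.00 min and 12.0 min, which stand at 0% and 1.9%.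

8. The forecast gives 1.5% for west, 26% for east, 18% for south-east and 0.7% for north-west, with east and south-east figures higher than this reckoning's, and states: “East should be highest.”

9. The flasks give 0.149% in west, 28.6% in east, 16.1% in south-east and 0.111% in north-west, so east holds the most target. East stands 4 points above the reckoning.

    starting material → intermediate A (k = 0.0350 /s, Ea = 92.0 kJ/mol)
    intermediate A → intermediate B (k = 0.00480 /s, Ea = 93.0 kJ/mol)
    intermediate B → intermediate C (k = 0.0140 /s, Ea = 85.0 kJ/mol)
    intermediate C → target (k = 0.00650 /s, Ea = 81.0 kJ/mol)
    target → over-reaction product A (k = 0.00200 /s, Ea = 78.0 kJ/mol)
    target → over-reaction product B (k = 8.60 × 10⁻⁶ /s, Ea = 104 kJ/mol)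
    starting material + protic impurity → quenched substrate (k = 0.130 /M/s, Ea = 70.0 kJ/mol)
    (constants at 35 °C)

At 4.00 min in east, target is made more slowly than it is used up, at 0.180 times that rate, so the amount of target in east is falling at that moment. East read at 6.0 min has a beta-equivalent time of 14.0 min, where interpolation between the beta readings at 10.0 min and 15.0 min gives 9.87%, and that flask holds 11.5% target.

(Readings and results come from a simulation with made-up constants, and the scatter is random.)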